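## Retrosynthetic overview

1. Target 19 ⇐ benzilic ester 1,2-shift (ring contraction 6→5, MeOH) of the (7R)-7-acetoxy-5,6,8-trione 17 ⇐ enantioselective C7 acetoxylation of hydroxyquinone 16 (one flask, last step).
2. 16 ⇐ lateral acylation of the 4-methylnicotinate 10 with Weinreb amide 11, Claisen ring closure and air oxidation (one flask).
3. 10 ⇐ Suzuki coupling of chloropyridine 9 with dienyl boronate 4; 9 ⇐ 5-bromo-2-chloropyridine 5 (C4 methylation, then Br → CO2Me).
4. 4 ⇐ enal 3 (boron-Wittig) ⇐ (S)-2-methylbutan-1-ol 1 (oxidation/Wittig).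
5. Ring order: pyridine bought; six-membered carbocycle closed in step 6; contracted to the cyclopentanone in step 7.

Assumption: 2-(triphenylphosphoranylidene)propanal, bis(pinacolboryl)methane and the chiral iodane A (made beforehand from the (R,R)-iodoarene and peracetic acid) are treated as reagents.

Isoquinoline locants (C5–C8) are used for 15–18; isoquinoline C7 becomes C6 of 19, and its CIP descriptor changes from R to S without any change in space.

## Route

Step 1
Reactants: 1 (S)-2-methylbutan-1-ol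
Product: 3 (2E,4S)-2,4-dimethylhex-2-enal, via (S)-2-methylbutanal 2 (not isolated)
Conditions: Cu(MeCN)4OTf/bpy/TEMPO (5 mol % each), NMI (10 mol %), O2 (balloon), MeCN, rt; then N2, Ph3P=C(Me)CHO, 70 °C
Reagents that add atoms: 2-(triphenylphosphoranylidene)propanal, CC(C=O)=P(c1ccccc1)(c1ccccc1)c1ccccc1
Why: Cu/TEMPO aerobic oxidation gives the α-branched aldehyde without touching the stereocenter (taken from 1), and the stabilised ylide traps it in the same flask by an E-selective Wittig olefination.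

Step 2
Reactants: 3 (2E,4S)-2,4-dimethylhex-2-enal
Product: 4 2-[(1E,3E,5S)-3,5-dimethylhepta-1,3-dien-1-yl]-4,4,5,5-tetramethyl-1,3,2-dioxaborolane
Conditions: CH2(Bpin)2, LiTMP, THF, 0 °C; then 3, −78 °C → rt
Reagents that add atoms: bis(pinacolboryl)methane, CC1(C)OB(CB2OC(C)(C)C(C)(C)O2)OC1(C)C
Why: Boron-Wittig olefination: the α-boryl carbanion adds 1,2 to the enal and syn B–O elimination gives the (E)-alkenyl boronate.

Step 3
Reactants: 5 5-bromo-2-chloropyridine
Product: 7 5-bromo-2-chloro-4-methylpyridine, via 4-lithiopyridine 6 (not isolated)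
Conditions: LDA, THF, −78 °C; MeI, −78 °C → rt
Reagents that add atoms: iodomethane, CI
Why: Directed ortho-lithiation: LDA removes H-4 next to bromine at −78 °C (too cold for a halogen dance) and the aryllithium is methylated by SN2.

Step 4
Reactants: 7 5-bromo-2-chloro-4-methylpyridine
Product: 9 methyl 6-chloro-4-methylpyridine-3-carboxylate, via pyridylmagnesium chloride 8 (not isolated)
Conditions: iPrMgCl·LiCl, THF, −15 → 0 °C; then added to ClCO2Me, −40 °C → rt
Reagents that add atoms: methyl chloroformate, COC(Cl)=O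
Why: Br/Mg exchange with the turbo-Grignard is much faster than attack at the 2-chloride, and inverse-addition acylation of the pyridyl Grignard with the chloroformate stops at the ester.

Step 5
Reactants: 9 methyl 6-chloro-4-methylpyridine-3-carboxylate; 4 dienyl boronate
Product: 10 methyl 6-[(1E,3E,5S)-3,5-dimethylhepta-1,3-dien-1-yl]-4-methylpyridine-3-carboxylate
Conditions: Pd(dppf)Cl2 (3 mol %), K3PO4, THF/H2O (10:1), 60 °C
Reagents that add atoms: none
Why: Suzuki–Miyaura coupling at the ester-activated 2-chloropyridine; the alkene geometry of the boronate is retained.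

Step 6
Reactants: 10 methyl 6-dienyl-4-methylpyridine-3-carboxylate; 11 N-methoxy-N-methylpropanamide
Product: 16 3-[(1E,3E,5S)-3,5-dimethylhepta-1,3-dien-1-yl]-6-hydroxy-7-methylisoquinoline-5,8-dione, via benzylic lithium 12 (not isolated), via tetrahedral adduct 13 (not isolated), via keto ester 14 (not isolated), via isoquinoline-6,8-diol 15 (not isolated)
Conditions: LDA, THF, −78 °C; 11, −78 → −40 °C; NaOMe/MeOH, → rt (Ar); O2, rt; aq. HCl
Reagents that add atoms: dioxygen, O=O
Why: Lateral (ortho-toluate type) lithiation of the ester- and aza-activated 4-methyl group and C-acylation by the Weinreb amide give the ketone on methanol quench; Claisen (Dieckmann-type) closure onto the neighbouring ester gives the aromatic 6,8-diol (the competing enol lactone reopens under NaOMe), whose anion is oxidised by O2 to the 2-hydroxy-1,4-quinone.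

Step 7
Reactants: 16 3-dienyl-6-hydroxy-7-methylisoquinoline-5,8-dione
Product: 19 methyl (5R,6S)-6-acetoxy-3-[(1E,3E,5S)-3,5-dimethylhepta-1,3-dien-1-yl]-5-hydroxy-6-methyl-7-oxo-6,7-dihydro-5H-cyclopenta[c]pyridine-5-carboxylate, via trione 17 (not isolated), via hemiketal 18 (not isolated)
Conditions: iodane A (1.1 equiv), CH2Cl2, −40 °C; then MeOH (20 equiv), Et3N (1.5 equiv), −40 → 0 °C
Reagents that add atoms: iodane A, (R,R)-2-(diacetoxy-λ3-iodanyl)-1,3-bis[1-(mesitylcarbamoyl)ethoxy]benzene, C[C@@H](Oc1cccc(O[C@H](C)C(=O)Nc2c(C)cc(C)cc2C)c1I(OC(C)=O)OC(C)=O)C(=O)Nc1c(C)cc(C)cc1C; methanol, CO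
Why: Proposed new method: reagent-controlled enantioselective Wessely-type acetoxylation of a 2-hydroxy-1,4-quinone, in which the acidic enol OH exchanges onto I(III) and acetate is delivered to one face of C7 inside the C2-symmetric lactamide pocket with loss of ArI, setting C7 (R in 17; the sense cannot be predicted, so the mirror-image reagent is used if it proves opposite), the closest known reaction types being chiral aryl-λ3-iodane oxidative dearomatisation of naphthols and PhI(OAc)2 α-acetoxylation of 1,3-dicarbonyls; the vicinal trione then adds MeOH at C6 and undergoes the benzilic ester rearrangement (C7 migrates from C6 to C5 with retention, ring contraction), and the former C6 is expected to end up as CO2Me on the face of the smaller OAc group with the C5 alkoxide anti to the acetoxy dipole, which sets C5 (R) with OH trans to OAc.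

## Compound list

1 | (S)-2-methylbutan-1-ol | CC[C@H](C)CO | starting material
2 | (S)-2-methylbutanal | CC[C@H](C)C=O | intermediate
3 | (2E,4S)-2,4-dimethylhex-2-enal | CC[C@H](C)/C=C(C)/C=O | intermediate
4 | 2-[(1E,3E,5S)-3,5-dimethylhepta-1,3-dien-1-yl]-4,4,5,5-tetramethyl-1,3,2-dioxaborolane | CC[C@H](C)/C=C(C)/C=C/B1OC(C)(C)C(C)(C)O1 | intermediate
5 | 5-bromo-2-chloropyridine | Clc1ccc(Br)cn1 | starting material
6 | 5-bromo-2-chloro-4-lithiopyridine | [Li]c1cc(Cl)ncc1Br | intermediate
7 | 5-bromo-2-chloro-4-methylpyridine | Cc1cc(Cl)ncc1Br | intermediate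
8 | (6-chloro-4-methylpyridin-3-yl)magnesium chloride (LiCl complex) | Cc1cc(Cl)ncc1[Mg]Cl | intermediate
9 | methyl 6-chloro-4-methylpyridine-3-carboxylate | COC(=O)c1cnc(Cl)cc1C | intermediate
10 | methyl 6-[(1E,3E,5S)-3,5-dimethylhepta-1,3-dien-1-yl]-4-methylpyridine-3-carboxylate | CC[C@H](C)/C=C(C)/C=C/c1cc(C)c(cn1)C(=O)OC | intermediate
11 | N-methoxy-N-methylpropanamide | CCC(=O)N(C)OC | starting material
12 | methyl 6-[(1E,3E,5S)-3,5-dimethylhepta-1,3-dien-1-yl]-4-(lithiomethyl)pyridine-3-carboxylate | CC[C@H](C)/C=C(C)/C=C/c1cc(C[Li])c(cn1)C(=O)OC | intermediate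
13 | lithium alkoxide of the N-methoxy-N-methyl hemiaminal from 12 and 11 (tetrahedral adduct, both epimers) | CC[C@H](C)/C=C(C)/C=C/c1cc(CC(CC)(O[Li])N(C)OC)c(cn1)C(=O)OC | intermediate
14 | methyl 6-[(1E,3E,5S)-3,5-dimethylhepta-1,3-dien-1-yl]-4-(2-oxobutyl)pyridine-3-carboxylate | CC[C@H](C)/C=C(C)/C=C/c1cc(CC(=O)CC)c(cn1)C(=O)OC | intermediate
15 | 3-[(1E,3E,5S)-3,5-dimethylhepta-1,3-dien-1-yl]-7-methylisoquinoline-6,8-diol | CC[C@H](C)/C=C(C)/C=C/c1cc2cc(O)c(C)c(O)c2cn1 | intermediate
16 | 3-[(1E,3E,5S)-3,5-dimethylhepta-1,3-dien-1-yl]-6-hydroxy-7-methylisoquinoline-5,8-dione | CC[C@H](C)/C=C(C)/C=C/c1cc2c(cn1)C(=O)C(C)=C(O)C2=O | intermediate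
17 | (7R)-3-[(1E,3E,5S)-3,5-dimethylhepta-1,3-dien-1-yl]-7-methyl-5,6,8-trioxo-5,6,7,8-tetrahydroisoquinolin-7-yl acetate | CC[C@H](C)/C=C(C)/C=C/c1cc2c(cn1)C(=O)[C@@](C)(OC(C)=O)C(=O)C2=O | intermediate
18 | (7R)-3-[(1E,3E,5S)-3,5-dimethylhepta-1,3-dien-1-yl]-6-hydroxy-6-methoxy-7-methyl-5,8-dioxo-5,6,7,8-tetrahydroisoquinolin-7-yl acetate (C6 hemiketal, both epimers) | CC[C@H](C)/C=C(C)/C=C/c1cc2c(cn1)C(=O)[C@@](C)(OC(C)=O)C(O)(OC)C2=O | intermediate
19 | methyl (5R,6S)-6-acetoxy-3-[(1E,3E,5S)-3,5-dimethylhepta-1,3-dien-1-yl]-5-hydroxy-6-methyl-7-oxo-6,7-dihydro-5H-cyclopenta[c]pyridine-5-carboxylate | CC[C@H](C)/C=C(C)/C=C/c1cc2c(cn1)C(=O)[C@@](C)(OC(C)=O)[C@@]2(O)C(=O)OC | target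

## Step count and risks

Total steps: 7. Longest linear sequence: 5 (steps 3, 4, 5, 6, 7; equally 1, 2, 5, 6, 7).

**Step 7 (the proposed new step).** The ee and even the facial sense at C7 are untested on a hydroxyquinone, and the I(III) reagent must leave the diene alone. The C5 selectivity rests on a steric and dipole argument only. A base-induced retro-Claisen/aldol pathway would give the same constitution but scramble C7, which is why only a buffered amine at ≤0 °C is used. The fallback uses known chemistry, sets out from 16 and comes back at 19. Achiral PhI(OAc)2 in CH2Cl2 at 0 °C (ordinary α-acetoxylation of an enolised 1,3-dicarbonyl) gives 17 together with its C7 epimer, (7S)-3-[(1E,3E,5S)-3,5-dimethylhepta-1,3-dien-1-yl]-7-methyl-5,6,8-trioxo-5,6,7,8-tetrahydroisoquinolin-7-yl acetate F1, about 1:1. The same MeOH/Et3N contraction then gives 19 and methyl (5S,6R)-6-acetoxy-3-[(1E,3E,5S)-3,5-dimethylhepta-1,3-dien-1-yl]-5-hydroxy-6-methyl-7-oxo-6,7-dihydro-5H-cyclopenta[c]pyridine-5-carboxylate F2. These two are diastereomers through the side-chain center and are separated by preparative HPLC on a chiral stationary phase.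

**Step 6.** Four events run in one flask. The weak points are O- versus C-cyclisation of the keto ester, over-oxidation of the hydroxyquinone by peroxide formed in base/air, and deprotonation of the side chain. The fallback sets out from 9 and comes back at 16. LDA then methyl methacrylate (Michael–Dieckmann annulation) gives methyl 3-chloro-7-methyl-8-oxo-5,6,7,8-tetrahydroisoquinoline-7-carboxylate F3. Krapcho dealkoxycarbonylation (LiCl, wet DMSO, 140 °C) gives 3-chloro-7-methyl-6,7-dihydroisoquinolin-8(5H)-one F4. KOtBu/O2 autoxidation of this tetralone-type ketone gives 3-chloro-6-hydroxy-7-methylisoquinoline-5,8-dione F5. Suzuki coupling of F5 with 4 (one extra equivalent of base for the acidic OH) gives 16.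

**Step 2.** The bulky α-boryl carbanion may add 1,4 to the α-branched enal or give a poorer E/Z ratio. The fallback sets out from 3 and comes back at 4. Ohira–Bestmann homologation (dimethyl (1-diazo-2-oxopropyl)phosphonate, K2CO3, MeOH, 0 °C) gives (3E,5S)-3,5-dimethylhept-3-en-1-yne F6. Cp2Zr(H)Cl-catalysed syn-hydroboration with pinacolborane then gives 4.

## Further compounds

F1 | step 7 | (7S)-3-[(1E,3E,5S)-3,5-dimethylhepta-1,3-dien-1-yl]-7-methyl-5,6,8-trioxo-5,6,7,8-tetrahydroisoquinolin-7-yl acetate | CC[C@H](C)/C=C(C)/C=C/c1cc2c(cn1)C(=O)[C@](C)(OC(C)=O)C(=O)C2=O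
F2 | step 7 | methyl (5S,6R)-6-acetoxy-3-[(1E,3E,5S)-3,5-dimethylhepta-1,3-dien-1-yl]-5-hydroxy-6-methyl-7-oxo-6,7-dihydro-5H-cyclopenta[c]pyridine-5-carboxylate | CC[C@H](C)/C=C(C)/C=C/c1cc2c(cn1)C(=O)[C@](C)(OC(C)=O)[C@]2(O)C(=O)OC
F3 | step 6 | methyl 3-chloro-7-methyl-8-oxo-5,6,7,8-tetrahydroisoquinoline-7-carboxylate (racemic) | COC(=O)C1(C)CCc2cc(Cl)ncc2C1=O
F4 | step 6 | 3-chloro-7-methyl-6,7-dihydroisoquinolin-8(5H)-one (racemic) | CC1CCc2cc(Cl)ncc2C1=O
F5 | step 6 | 3-chloro-6-hydroxy-7-methylisoquinoline-5,8-dione | CC1=C(O)C(=O)c2cc(Cl)ncc2C1=O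
F6 | step 2 | (3E,5S)-3,5-dimethylhept-3-en-1-yne | CC[C@H](C)/C=C(C)/C#C
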